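**The cedar puzzle.** The cedar run seemed to contradict itself. At 5.00 min it held 17.1% self-condensation product against 6.6% target, yet at 60.0 min target led, 50.4% to 45.1%.

| flask | substrate | partner | protic impurity | free catalyst | remark | time |
|---|---|---|---|---|---|---|
| cedar | 0.12 M | 0.12 M | 0.060 M | 3 mM | run made earlier |  |
| elm | 0.12 M | 0.080 M | 0.060 M | 3 mM | run made earlier |  |
| maple | 0.12 M | 0.18 M | 0.060 M | 3 mM | run made earlier |  |
| west | 0.12 M | 0.120 M | 0.0600 M | 3.0 mM | everything together at the start | 1.0 h |
| north | 0.12 M (fed, over 12 min) | 0.120 M | 0.0600 M | 3.0 mM | all else is in the flask from the start; the feed brings no volume worth counting | 1.0 h |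
| north-east | 0.12 M | 0.120 M (fed, over 12 min) | 0.0600 M | 3.0 mM | all else is in the flask from the start; the feed brings no volume worth counting | 1.0 h |
| east | 0.12 M | 0.120 M (in portions, 4, over 12 min) | 0.0600 M | 3.0 mM | first portion at the start, last at 12 min | 1.0 h |

- cedar (time / min: target / %, self-condensation product / %, substrate / %): 5.00: 6.6, 17.1, 73.3; 12.0: 13.4, 29.4, 53.3; 25.0: 29.2, 40.4, 30.7; 60.0: 50.4, 45.1, 6.0
- elm (time / min: target / %, self-condensation product / %, substrate / %): 10.0: 11.3, 26.8, 58.3; 20.0: 18.8, 37.3, 39.4; 25.0: 23.4, 41.3, 33.4; 40.0: 31.8, 47.0, 21.0
- maple (time / min: target / %, self-condensation product / %, substrate / %): 5.00: 6.4, 14.8, 73.2; 12.0: 17.3, 28.4, 50.7; 25.0: 33.3, 37.1, 24.4; 40.0: 47.7, 38.9, 9.4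

(standard deviation of a reading: 1 percentage point)

- in percentages every species weighs as the substrate in it: one self-condensation product counts as two

- which flask leads in share of target in target plus self-condensation product ("all alike" within 1.5 percentage points) (west / north / north-east / east / all alike)
- share of target in target plus self-condensation product at the end, west
- share of target in target plus self-condensation product at the end, north
- share of target in target plus self-condensation product at the end, north-east
- share of target in target plus self-condensation product at the end, east

**Dropping time.** I divided one gain by the other, so that time fell out. Between 12.0 min and 25.0 min cedar gained 11 percentage points self-condensation product and 16 points target, a selectivity factor of 0.696 at a mean substrate of 42.0%. Target's rate over the first 5.00 min was 1.09 times its rate in that window, so I took it as roughly independent of substrate and self-condensation as second order. The factor then goes as the square of [substrate], and it reaches one at 50.3% of the charge, the crossover level. Cedar stood at 53.3% at 12.0 min, so its early lead belonged to the time above that level.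

**Reckoning north.** During the feed, target at that rate reaches 14.6%, and substrate climbs towards 85.4%. A square on a steady rise averages a third of its peak, so self-condensation product comes to 14.0%. North's factor over the feed is thus 0.959, against cedar's 2.19. Substrate then stands at 71.4%, near cedar's 73.3% at 5.00 min, so I set the end of north's feed against that moment of cedar, and north's end then falls at 53.0 min on cedar's clock. Interpolating in a straight line between cedar's readings at 25.0 min and 60.0 min, I added cedar's gains up to that time and got 54.1% target, 41.1% self-condensation product and a share of 56.9%. At 25.0 min the share was 36.2% in elm and 47.3% in maple, so I put both partner-fed flasks below west.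

**The result.** The forecast gave 53% for west, 58% for north, 49% for north-east and 50% for east, with the words “North should lead”. The flasks gave 53.3%, 56.4%, 50.3% and 50.6%, so north leads, 0.50 points under my reckoning.

    catalyst intermediate D → free catalyst + target (k = 0.0680 s⁻¹)
    partner + protic impurity → quenched reagent (k = 0.00500 M⁻¹ s⁻¹)
    2 substrate → self-condensation product (k = 0.00320 M⁻¹ s⁻¹)
    substrate + catalyst intermediate B → spent catalyst (k = 0.00630 M⁻¹ s⁻¹)
    catalyst intermediate B → by-product + catalyst intermediate C (k = 0.360 s⁻¹)
    substrate + free catalyst → catalyst intermediate A (k = 1.40 M⁻¹ s⁻¹)
    partner + catalyst intermediate A → catalyst intermediate B (k = 0.210 M⁻¹ s⁻¹)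
    catalyst intermediate C → catalyst intermediate D (k = 0.0240 s⁻¹)

**North's balance.** Mean [substrate] in north over the first 12 min was 0.0478 M, less than the crossover of 0.0604 M. At 0.371 h north used substrate 1.0 times as fast through free catalyst as through self-condensation.

**Later north.** At 1.00 h north held 8.80% substrate, which gives a factor of 0.0306, so hardly any of that rest should become self-condensation product. Read at 2.5 h, north showed 39.2% self-condensation product, 60.7% target and a share of 60.8%.

The readings were generated by integration with constants of no real substance.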